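**Retrosynthetic overview**

1. The target is two fully substituted phloroglucinol-type rings joined by one CH2. The last disconnections are four O-benzyl groups and the two isobutyryl C–C bonds (C6 of ring A, C5' of ring B), which go onto the only free ring positions together.
2. The strategy rests on ring A: C1 OMe, C2 Me, C3 OH, C4 bridge CH2, C5 OMe, C6 isobutyryl. Its single free phenol (C3) sits between two carbon substituents, with methyl ethers at C1 and C5. A vinylketene/ynol ether benzannulation gives this pattern: the ketene carbonyl becomes C3–OH and each partner brings one OMe.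
3. Key disconnection: ring A is split into cyclobutenone 6 and the ring B propargylic methyl ynol ether 15. C3–C4 and C5–C6 form in the (2+2) step, C2–C3 in the 6-pi closure.
4. Cyclobutenone 6 comes from methylketene and methoxyacetylene 3. Ynol ether 15 comes from the acetylide of 3 and a ring B benzylic chloride made from 2-methylphloroglucinol 7.
5. Ring order: ring B is bought as an arene, the four-membered ring of 6 is made in step 2, and ring A is the only aromatic ring built, closed in step 7.

Key step: step 7

Remark: the target has no stereocentre, so 6 is used as the racemate; ring B is numbered C1' (bridge), C2' OH, C3' Me, C4' OH, C5' isobutyryl, C6' OH.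

**Route**

Step 1
Reactants: 1 chloroacetaldehyde dimethyl acetal
Product: 3 methoxyacetylene, via sodium methoxyacetylide 2 (not isolated)
Conditions: NaNH2 (3 equiv), liq. NH3, −33 °C; NH3 evaporated; cold aq NaCl, −70 °C to rt, volatile product distilled into a −78 °C trap
Reagents that add atoms: none
Why: Base-induced elimination of methanol and then of HCl from the chloroacetal, followed by deprotonation, is the established preparation of alkoxyacetylides, and the cold aqueous quench should protonate the acetylide so that the alkyne distils out.

Step 2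
Reactants: 3 methoxyacetylene (2 equiv); 4 propionyl chloride
Product: 6 3-methoxy-4-methylcyclobut-2-en-1-one (racemic), via methylketene 5 (not isolated)
Conditions: Et3N (1.2 equiv), Et2O, slow addition of 4, −10 °C to rt
Reagents that add atoms: none
Why: Dehydrochlorination of 4 gives methylketene, which should undergo ketene–ynol ether (2+2) cycloaddition with its carbonyl carbon bonding to the unsubstituted nucleophilic alkyne carbon, placing OMe at C3 and Me at C4; the new centre forms as the racemate and is erased in step 7.

Step 3
Reactants: 7 2-methylphloroglucinol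
Product: 8 1,3,5-tris(benzyloxy)-2-methylbenzene
Conditions: BnBr (3.3 equiv), K2CO3, DMF, N2, rt to 60 °C
Reagents that add atoms: benzyl bromide, BrCc1ccccc1
Why: Williamson ether synthesis, in which carbonate in a dipolar aprotic solvent favours O- over C-benzylation of the phloroglucinol anion and should give the symmetrical triether.

Step 4
Reactants: 8 1,3,5-tris(benzyloxy)-2-methylbenzene
Product: 10 2,4,6-tris(benzyloxy)-3-methylbenzaldehyde, via aryl iminium chloride 9 (not isolated)
Conditions: POCl3 (1.3 equiv), DMF, 0 to 50 °C; then H2O, rt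
Reagents that add atoms: N,N-dimethylformamide, CN(C)C=O; water, O
Why: Vilsmeier–Haack formylation of a phloroglucinol triether, where the two free ring positions are equivalent by symmetry and the first formyl group deactivates the ring against a second substitution.

Step 5
Reactants: 10 2,4,6-tris(benzyloxy)-3-methylbenzaldehyde
Product: 11 [2,4,6-tris(benzyloxy)-3-methylphenyl]methanol
Conditions: NaBH4, THF–MeOH, 0 °C; then H2O
Reagents that add atoms: none
Why: Borohydride reduction of an aryl aldehyde, with a neutral work-up so that the acid-labile trialkoxybenzyl alcohol should survive.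

Step 6
Reactants: 11 [2,4,6-tris(benzyloxy)-3-methylphenyl]methanol; 3 methoxyacetylene (2.5 equiv)
Product: 15 1-methoxy-3-[2,4,6-tris(benzyloxy)-3-methylphenyl]prop-1-yne, via benzylic mesylate 12 (not isolated), via benzylic chloride 13 (not isolated), via lithium methoxyacetylide 14 (not isolated)
Conditions: 11, n-BuLi (1.0 equiv), THF, −78 °C; MsCl (1.0 equiv), −78 to −30 °C; transferred cold into 14 (from 3 and n-BuLi, THF, −78 °C), DMPU, −78 to 0 °C; chromatography on Et3N-deactivated silica
Reagents that add atoms: none
Why: Sulfonylation of the lithium alkoxide with chloride return, the established acid-free way to turn activated alkoxides into chlorides, should give the labile electron-rich benzylic chloride, and SN2 C-alkylation of the lithium alkoxyacetylide in the presence of DMPU then forms the propargylic C–C bond.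

Step 7
Reactants: 6 3-methoxy-4-methylcyclobut-2-en-1-one; 15 1-methoxy-3-[2,4,6-tris(benzyloxy)-3-methylphenyl]prop-1-yne
Product: 20 3,5-dimethoxy-2-methyl-6-{[2,4,6-tris(benzyloxy)-3-methylphenyl]methyl}phenol, via vinylketene 16 (not isolated), via vinylcyclobutenone 17 (not isolated), via dienylketene 18 (not isolated), via cyclohexadienone 19 (not isolated)
Conditions: 15 in degassed toluene at reflux (110 °C) under argon; 6 in toluene added slowly by syringe pump in a 1:1 molar ratio; reflux continued until 17 is consumed
Reagents that add atoms: none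
Why: Danheiser benzannulation: 6 should open by 4-pi electrocyclic cleavage of its C1–C4 bond to the methoxy vinylketene 16, which adds (2+2) across the ynol ether of 15 to give 17; 17 opens to the dienylketene 18, which closes to 19 and enolises to the phenol 20. The closest known reaction type is the thermal annulation of cyclobutenones with alkoxy- or siloxyalkynes to give resorcinol monoethers, so this is a known reaction on a new pair of partners. Ring A is closed by a thermally allowed disrotatory 6-pi electrocyclisation of the ketene carbon (future C3) onto the CHMe terminus (future C2), after the (2+2) step has formed C3–C4 and C5–C6. No stereocentre is set: the centre of 6 becomes an sp2 terminus and the centres of 17 and 19 are erased by ring opening and enolisation. The one selectivity needed is regiochemical, bridge carbon next to the phenol, and it is secured by polarity: the nucleophilic alkyne carbon remote from OMe, which bears the ring B benzyl group, bonds to the electrophilic ketene carbonyl carbon. The step is an addition followed by isomerisation in which every atom of 6 and of 15 is kept in 20, a methyl ynol ether has no retro-ene fragmentation open to it at this temperature, and slow addition of 6 keeps the vinylketene dilute so that capture by 15 should outrun its dimerisation.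

Step 8
Reactants: 20 3,5-dimethoxy-2-methyl-6-{[2,4,6-tris(benzyloxy)-3-methylphenyl]methyl}phenol
Product: 21 1-(benzyloxy)-3,5-dimethoxy-2-methyl-6-{[2,4,6-tris(benzyloxy)-3-methylphenyl]methyl}benzene
Conditions: BnBr (1.3 equiv), K2CO3, DMF, 50 °C
Reagents that add atoms: benzyl bromide, BrCc1ccccc1
Why: Williamson O-benzylation, which masks the ring A phenol so that step 9 can acylate only carbon and leaves all four protecting groups removable in one operation.

Step 9
Reactants: 21 tetrabenzyl ether from step 8; 22 2-methylpropanoic acid (isobutyric acid, 3 equiv)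
Product: 24 tetrabenzyl diketone, that is 21 bearing 2-methylpropanoyl groups at C6 of ring A and at C5' of ring B, via mixed anhydride 23 (not isolated)
Conditions: 22, (CF3CO)2O (3.5 equiv), CH2Cl2, 0 °C; then 21, 0 °C to rt
Reagents that add atoms: none
Why: Friedel–Crafts acylation by the mixed trifluoroacetic anhydride, in which each ring is a phloroglucinol triether with one free position (C6 para to the C3 oxygen and between two OMe, C5' between two OBn) and the absence of a chelating Lewis acid should spare the methyl ethers ortho to the new ketone.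

Step 10
Reactants: 24 tetrabenzyl diketone
Product: 25 1-[3-{[2-hydroxy-4,6-dimethoxy-3-methyl-5-(2-methylpropanoyl)phenyl]methyl}-2,4,6-trihydroxy-5-methylphenyl]-2-methylpropan-1-one (target)
Conditions: H2 (1 atm), 10% Pd/C, EtOAc–MeOH, rt
Reagents that add atoms: none
Why: Catalytic hydrogenolysis of the four aryl benzyl ethers, under which methyl ethers, hindered aryl ketones and the diarylmethane bridge should be inert.

**Compound list**

1 | chloroacetaldehyde dimethyl acetal | COC(CCl)OC | starting material
2 | sodium methoxyacetylide | [Na+].[C-]#COC | intermediate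
3 | methoxyacetylene | COC#C | intermediate
4 | propionyl chloride | CCC(=O)Cl | starting material
5 | methylketene (prop-1-en-1-one) | CC=C=O | intermediate
6 | 3-methoxy-4-methylcyclobut-2-en-1-one (racemic) | COC1=CC(=O)C1C | intermediate
7 | 2-methylphloroglucinol (2-methylbenzene-1,3,5-triol) | Cc1c(O)cc(O)cc1O | starting material
8 | 1,3,5-tris(benzyloxy)-2-methylbenzene | Cc1c(OCc2ccccc2)cc(OCc2ccccc2)cc1OCc2ccccc2 | intermediate
9 | N-{[2,4,6-tris(benzyloxy)-3-methylphenyl]methylidene}-N-methylmethanaminium chloride | C[N+](C)=Cc1c(OCc2ccccc2)cc(OCc2ccccc2)c(C)c1OCc2ccccc2.[Cl-] | intermediate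
10 | 2,4,6-tris(benzyloxy)-3-methylbenzaldehyde | O=Cc1c(OCc2ccccc2)cc(OCc2ccccc2)c(C)c1OCc2ccccc2 | intermediate
11 | [2,4,6-tris(benzyloxy)-3-methylphenyl]methanol | OCc1c(OCc2ccccc2)cc(OCc2ccccc2)c(C)c1OCc2ccccc2 | intermediate
12 | [2,4,6-tris(benzyloxy)-3-methylphenyl]methyl methanesulfonate | CS(=O)(=O)OCc1c(OCc2ccccc2)cc(OCc2ccccc2)c(C)c1OCc2ccccc2 | intermediate
13 | 1,3,5-tris(benzyloxy)-2-(chloromethyl)-4-methylbenzene | ClCc1c(OCc2ccccc2)cc(OCc2ccccc2)c(C)c1OCc2ccccc2 | intermediate
14 | lithium methoxyacetylide | [Li+].[C-]#COC | intermediate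
15 | 1-methoxy-3-[2,4,6-tris(benzyloxy)-3-methylphenyl]prop-1-yne | COC#CCc1c(OCc2ccccc2)cc(OCc2ccccc2)c(C)c1OCc2ccccc2 | intermediate
16 | (Z)-3-methoxypenta-1,3-dien-1-one (vinylketene) | C/C=C(\OC)C=C=O | intermediate
17 | 3-methoxy-4-[(Z)-1-methoxyprop-1-en-1-yl]-2-{[2,4,6-tris(benzyloxy)-3-methylphenyl]methyl}cyclobut-2-en-1-one (racemic) | COC1=C(Cc2c(OCc3ccccc3)cc(OCc3ccccc3)c(C)c2OCc3ccccc3)C(=O)C1/C(OC)=C/C | intermediate
18 | (3E,5Z)-3,5-dimethoxy-2-{[2,4,6-tris(benzyloxy)-3-methylphenyl]methyl}hepta-1,3,5-trien-1-one (dienylketene) | O=C=C(Cc1c(OCc2ccccc2)cc(OCc2ccccc2)c(C)c1OCc2ccccc2)/C(OC)=C\C(OC)=C\C | intermediate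
19 | 3,5-dimethoxy-6-methyl-2-{[2,4,6-tris(benzyloxy)-3-methylphenyl]methyl}cyclohexa-2,4-dien-1-one (racemic) | COC1=CC(OC)=C(Cc2c(OCc3ccccc3)cc(OCc3ccccc3)c(C)c2OCc3ccccc3)C(=O)C1C | intermediate
20 | 3,5-dimethoxy-2-methyl-6-{[2,4,6-tris(benzyloxy)-3-methylphenyl]methyl}phenol | COc1cc(OC)c(Cc2c(OCc3ccccc3)cc(OCc3ccccc3)c(C)c2OCc3ccccc3)c(O)c1C | intermediate
21 | 1-(benzyloxy)-3,5-dimethoxy-2-methyl-6-{[2,4,6-tris(benzyloxy)-3-methylphenyl]methyl}benzene | COc1cc(OC)c(Cc2c(OCc3ccccc3)cc(OCc3ccccc3)c(C)c2OCc3ccccc3)c(OCc2ccccc2)c1C | intermediate
22 | 2-methylpropanoic acid (isobutyric acid) | CC(C)C(=O)O | starting material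
23 | 2-methylpropanoic trifluoroacetic anhydride | CC(C)C(=O)OC(=O)C(F)(F)F | intermediate
24 | tetrabenzyl diketone: 21 with 2-methylpropanoyl at C6 (ring A) and C5' (ring B) | COc1c(C(=O)C(C)C)c(OC)c(Cc2c(OCc3ccccc3)c(C(=O)C(C)C)c(OCc3ccccc3)c(C)c2OCc3ccccc3)c(OCc2ccccc2)c1C | intermediate
25 | 1-[3-{[2-hydroxy-4,6-dimethoxy-3-methyl-5-(2-methylpropanoyl)phenyl]methyl}-2,4,6-trihydroxy-5-methylphenyl]-2-methylpropan-1-one | COc1c(C)c(O)c(Cc2c(O)c(C)c(O)c(C(=O)C(C)C)c2O)c(OC)c1C(=O)C(C)C | target

**Step count**

Total: 10 steps. Longest linear sequence: 8 steps (steps 3 to 10, from 7). Steps 1 and 2 form the side branch to 6, and step 1 also feeds step 6.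

**Steps most likely to fail**

Step 7 (key step). The vinylogous-ester cyclobutenone may open too slowly, so that dimerisation of the vinylketene and thermal degradation of the ynol ether outrun the cycloaddition. Some of the product phenol may also be O-acylated by the vinylketene; brief KOH/MeOH treatment of the crude mixture would cleave such esters. Fallback: generate the same vinylketene 16 without the cyclobutenone, at or below room temperature. It sets out from 15 and commercial methyl 3-oxopentanoate (CCC(=O)CC(=O)OC). Enol etherification with HC(OMe)3 and catalytic H2SO4 in MeOH should give methyl (E)-3-methoxypent-2-enoate F1. Saponification (LiOH, aq MeOH, cold acidification to pH 4) should give (E)-3-methoxypent-2-enoic acid F2, and (COCl)2 with catalytic DMF in CH2Cl2 should give (E)-3-methoxypent-2-enoyl chloride F3. Slow addition of F3 to 15 and Et3N in CH2Cl2 should effect 1,4-dehydrochlorination to 16, which is trapped by 15 as 17. Gentle heating in toluene then takes 17 through 18 and 19, and the route is rejoined at 20.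

Step 6. The electron-rich benzylic chloride 13 may ionise and alkylate the free C5' position of another molecule (oligomerisation) before the acetylide captures it. Fallback: carry the bridge carbon at the carbinol oxidation level so that no benzylic halide is needed. It sets out from aldehyde 10. Addition of lithium methoxyacetylide 14 (THF, −78 °C) and in situ O-methylation of the alkoxide (MeI, DMPU, −78 °C to rt) should give racemic 1,3,5-tris(benzyloxy)-2-(1,3-dimethoxyprop-2-yn-1-yl)-4-methylbenzene F4. Benzannulation of F4 with 6 under the conditions of step 7 should give racemic 3,5-dimethoxy-2-{methoxy[2,4,6-tris(benzyloxy)-3-methylphenyl]methyl}-6-methylphenol F5. Ionic hydrogenation of the doubly benzylic methyl ether (Et3SiH, CF3CO2H, CH2Cl2, −40 °C) then removes the methoxy group, and the route is rejoined at 20.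

Step 9. The trifluoroacetic acid released may cause ipso attack or protodealkylation at the bridge (retro-Friedel–Crafts cleavage of the diarylmethane) or loss of benzyl groups, and trifluoroacetylation may compete. Fallback: acid-free acylation through aryllithiums. It sets out from 21. NBS (2 equiv, MeCN, 0 °C) should brominate the two free positions to give the C6,C5'-dibromide F6. Bromine–lithium exchange (t-BuLi, THF, −78 °C) and addition to isobutyraldehyde should give the bis(1-hydroxy-2-methylpropyl) compound F7 as a diastereomer mixture. Dess–Martin periodinane oxidation of both carbinols then rejoins the route at 24.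

**Further compounds**

F1 | step 7 | methyl (E)-3-methoxypent-2-enoate | CO/C(CC)=C/C(=O)OC
F2 | step 7 | (E)-3-methoxypent-2-enoic acid | CO/C(CC)=C/C(=O)O
F3 | step 7 | (E)-3-methoxypent-2-enoyl chloride | CO/C(CC)=C/C(=O)Cl
F4 | step 6 | 1,3,5-tris(benzyloxy)-2-(1,3-dimethoxyprop-2-yn-1-yl)-4-methylbenzene (racemic) | COC#CC(OC)c1c(OCc2ccccc2)cc(OCc2ccccc2)c(C)c1OCc2ccccc2
F5 | step 6 | 3,5-dimethoxy-2-{methoxy[2,4,6-tris(benzyloxy)-3-methylphenyl]methyl}-6-methylphenol (racemic) | COc1cc(OC)c(C(OC)c2c(OCc3ccccc3)cc(OCc3ccccc3)c(C)c2OCc3ccccc3)c(O)c1C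
F6 | step 9 | 21 brominated at C6 (ring A) and C5' (ring B) | COc1c(Br)c(OC)c(Cc2c(OCc3ccccc3)c(Br)c(OCc3ccccc3)c(C)c2OCc3ccccc3)c(OCc2ccccc2)c1C
F7 | step 9 | 21 bearing 1-hydroxy-2-methylpropyl at C6 and C5' (diastereomer mixture) | COc1c(C(O)C(C)C)c(OC)c(Cc2c(OCc3ccccc3)c(C(O)C(C)C)c(OCc3ccccc3)c(C)c2OCc3ccccc3)c(OCc2ccccc2)c1C
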